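**Assumption:** the target is taken exactly as the given SMILES, i.e. (5R,6S,7R,8S,10R) in germacrane numbering (C‑1 ketone, C‑2=C‑3 furanone, C‑4=C‑15, C‑5 OH, C‑6/C‑12 lactone, C‑11=C‑13, C‑8 ester, C‑10 quaternary, C‑14 methyl). Atom labels "C‑n" use this numbering; plain numbers are compounds.

## Retrosynthetic overview

1. Target ⇐ methacryloylation of C‑8–OH and removal of a C‑5 silyl ether.
2. Key step: the C‑7–C‑8 bond is made last, by SmI2 ketyl‑radical cyclisation of a C‑8 aldehyde onto a 3‑(sulfonylmethyl)butenolide. Sulfinate expulsion closes the ten‑membered carbocycle, sets C‑7 and C‑8, and reveals the α‑methylene lactone in one operation.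
3. C‑5–C‑6 comes from a catalytic asymmetric anti‑selective vinylogous Mukaiyama aldol between a 2‑silyloxyfuran (from tulipalin A) and a 2‑(furanonyl)acrolein.
4. C‑5 and C‑15 are grafted onto the 5‑methyl group of the furanone (γ‑formylation, then α‑methylenation); C‑10 is set by Pd‑catalysed asymmetric allylation of 2,5‑dimethylfuran‑3(2H)‑one.
5. Ring order: furanone (purchased) → butenolide (from tulipalin A) → ten‑membered carbocycle (radical step, last).

## Route

**Step 1**
Reactants: 1, 2,5‑dimethylfuran‑3(2H)‑one (racemic, C‑2–H enolisable); 2, allyl methyl carbonate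
Product: 3, (R)‑2‑allyl‑2,5‑dimethylfuran‑3(2H)‑one
Conditions: Pd2(dba)3·CHCl3 (2.5 mol %), (R,R)‑ANDEN‑phenyl Trost ligand (6 mol %), toluene, 0 °C → rt (use the ligand antipode if the sense of induction proves opposite; 3 is needed as R)
Reagents that add atoms: allyl methyl carbonate (2), C=CCOC(=O)OC (allyl group = C‑9, C‑8 and one carbon removed later)
Why: Trost asymmetric allylic alkylation of the aromatic 3‑furanolate (a stabilised prochiral enolate, like oxindole or azlactone enolates); C‑2 attack restores the vinylogous ester and creates C‑10, the ligand pocket selects the enolate face, and O‑allylation is reversible under Pd(0).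

**Step 2**
Reactants: 3; 4, ethyl formate
Product: 5, (R)‑2‑(2‑allyl‑2‑methyl‑3‑oxo‑2,3‑dihydrofuran‑5‑yl)acetaldehyde (mostly its enol tautomer)
Conditions: LDA (2.2 equiv), THF, −78 °C; HCO2Et, −78 → −20 °C; AcOH quench
Reagents that add atoms: ethyl formate (4), CCOC=O (CHO = C‑5 and its oxygen)
Why: with C‑2 quaternary the 5‑methyl group is the only enolisable site; its extended dienolate is C‑formylated at the exocyclic carbon (crossed Claisen condensation), with no stereocentre touched.

**Step 3**
Reactants: 5; 6, Eschenmoser's salt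
Product: 7, (R)‑2‑(2‑allyl‑2‑methyl‑3‑oxo‑2,3‑dihydrofuran‑5‑yl)prop‑2‑enal (used at once, kept cold)
Conditions: CH2=NMe2+ I− (1.5 equiv), Et3N, CH2Cl2, 0 °C → rt
Reagents that add atoms: Eschenmoser's salt (6), C[N+](C)=C.[I-] (CH2 = C‑15)
Why: Mannich reaction at the enol carbon followed by in‑situ E1cB loss of Me2NH (standard α‑methylenation of an aldehyde) gives the 2‑substituted acrolein.

**Step 4**
Reactants: 8, tulipalin A (α‑methylene‑γ‑butyrolactone)
Product: 9, 3‑[(methylsulfonyl)methyl]furan‑2(5H)‑one
Conditions: MeSO2Na (1.5 equiv), I2 (1.2 equiv), MeOH, rt, ambient light; concentrate; DBU (2.2 equiv), CH2Cl2, 0 °C → rt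
Reagents that add atoms: sodium methanesulfinate, CS(=O)[O-].[Na+] (MeSO2 group)
Why: radical iodosulfonylation of the exo‑methylene (MeSO2I formed in situ), then dehydroiodination and base‑mediated vinyl‑to‑allyl sulfone isomerisation into the conjugated endocyclic butenolide, which is the thermodynamic isomer (same reaction type as the known methacrylate → 2‑(sulfonylmethyl)acrylate sequence).

**Step 5**
Reactants: 9
Product: 10, tert‑butyldimethyl({3‑[(methylsulfonyl)methyl]furan‑2‑yl}oxy)silane
Conditions: TBSOTf (1.1 equiv), Et3N (1.3 equiv), CH2Cl2, 0 °C; used crude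
Reagents that add atoms: TBSOTf, CC(C)(C)[Si](C)(C)OS(=O)(=O)C(F)(F)F
Why: O‑silylation and γ‑deprotonation give the aromatic 2‑silyloxyfuran (silyl dienol ether formation); γ‑deprotonation is preferred over the sulfonyl CH2 because it yields the aromatic furan.

**Step 6**
Reactants: 7; 10
Product: 11, (2R)‑2‑allyl‑5‑{(3R)‑3‑hydroxy‑3‑[(2S)‑4‑(methylsulfonylmethyl)‑5‑oxo‑2,5‑dihydrofuran‑2‑yl]prop‑1‑en‑2‑yl}‑2‑methylfuran‑3(2H)‑one
Conditions: SiCl4 (1.1 equiv), Denmark bisphosphoramide (5 mol %; (S,S) expected, the enantiomer giving Si‑face attack on the aldehyde), i‑Pr2NEt (10 mol %), CH2Cl2, −78 °C; aq. KF/NaHCO3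
Reagents that add atoms: none
Why: catalytic asymmetric vinylogous Mukaiyama aldol (Lewis‑base‑activated SiCl4); the silyloxyfuran adds through its γ‑carbon 1,2 to the enal. The catalyst controls the aldehyde face and the anti (erythro: O‑5/O‑6 anti in the C‑4–C‑7 zigzag) simple diastereoselection reported for this system with furan dienolates, giving 5R,6S; C‑10 is too remote to interfere.

**Step 7**
Reactants: 11
Product: 12, the C‑5 triethylsilyl ether of 11
Conditions: TESOTf (1.3 equiv), 2,6‑lutidine, CH2Cl2, −78 °C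
Reagents that add atoms: TESOTf, CC[Si](CC)(CC)OS(=O)(=O)C(F)(F)F
Why: standard silylation of the secondary allylic alcohol; the weak hindered base avoids γ‑deprotonation of the butenolide (C‑6 epimerisation).

**Step 8**
Reactants: 12
Product: 13, seco‑aldehyde: 2‑[(2R)‑2‑methyl‑3‑oxo‑5‑{(3R)‑3‑[(2S)‑4‑(methylsulfonylmethyl)‑5‑oxo‑2,5‑dihydrofuran‑2‑yl]‑3‑(triethylsilyloxy)prop‑1‑en‑2‑yl}‑2,3‑dihydrofuran‑2‑yl]acetaldehyde
Conditions: OsO4 (2 mol %), NaIO4 (4 equiv), 2,6‑lutidine (2 equiv), dioxane/H2O 3:1, rt; used directly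
Reagents that add atoms: OsO4/NaIO4/H2O (aldehyde oxygen), O=[Os](=O)(=O)=O and [O-]I(=O)(=O)=O.[Na+]
Why: Lemieux–Johnson cleavage; OsO4 takes the only electron‑rich monosubstituted alkene (the other three C=C are carbonyl‑conjugated and more substituted), and the lutidine buffer keeps the β‑oxy aldehyde from enolising (no retro‑oxa‑Michael at C‑10).

**Step 9 (key step)**
Reactants: 13
Product: 14, (5R,6S,7R,8S,10R)‑8‑hydroxy‑5‑(triethylsilyloxy)‑1‑oxo‑3,10‑epoxygermacra‑2,4(15),11(13)‑trien‑12,6‑olide (8‑O‑desmethacryloyl‑5‑O‑TES‑isogoiazensolide)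
Conditions: SmI2 (2.3 equiv, 0.1 M in THF) added over 1 h to 13 (2 mM, degassed THF), −78 → −40 °C, no HMPA or protic additive; pH 7 buffer at −78 °C
Reagents that add atoms: none
Why: Proposed new method: Sm(II) reduces the aliphatic aldehyde to the C‑8 ketyl radical, which adds 10‑exo to the unsubstituted β‑carbon (C‑7) of the butenolide; the resulting α‑lactonyl radical (or its Sm(III) enolate after a second electron transfer) irreversibly expels MeSO2•/MeSO2−, giving the 11(13)‑methylene lactone. C‑7 is set by attack anti to the C‑6–C‑5 bond (trans‑lactone; the syn mode needs a near‑eclipsed C‑5–C‑6–C‑7–C‑8 torsion in the furanone‑bridged ring). C‑8 is set by a staggered transition state with H‑8 between C‑6 and C‑11, the tether gauche to C‑6 and the bulky O–Sm outward, which corresponds to 8S. Closest known chemistry: SmI2 ketyl–olefin cyclisations onto enoates and butenolides (5‑ to 8‑membered rings) and radical addition/β‑sulfonyl fragmentation with 2‑(sulfonylmethyl)acrylates.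

**Step 10**
Reactants: 14; 15, methacryloyl chloride
Product: 16, 5‑O‑triethylsilyl‑isogoiazensolide
Conditions: methacryloyl chloride (3 equiv), Et3N, DMAP (0.2 equiv), CH2Cl2, 0 °C
Reagents that add atoms: methacryloyl chloride (15), C=C(C)C(Cl)=O
Why: DMAP‑catalysed acylation of the only free hydroxyl, with retention at C‑8; short exposure to amine at 0 °C is tolerated by the α‑methylene lactone.

**Step 11**
Reactants: 16
Product: 17, isogoiazensolide
Conditions: HF·pyridine, pyridine/THF, 0 °C
Reagents that add atoms: none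
Why: buffered fluoride desilylation of the TES ether; the methacrylate, α‑methylene lactone and furanone are stable to these conditions and no stereocentre is affected.

## Compound list

1 | 2,5‑dimethylfuran‑3(2H)‑one | CC1OC(C)=CC1=O | starting material
2 | allyl methyl carbonate | C=CCOC(=O)OC | starting material
3 | (R)‑2‑allyl‑2,5‑dimethylfuran‑3(2H)‑one | C=CC[C@@]1(C)OC(C)=CC1=O | intermediate
4 | ethyl formate | CCOC=O | starting material
5 | (R)‑2‑(2‑allyl‑2‑methyl‑3‑oxo‑2,3‑dihydrofuran‑5‑yl)acetaldehyde (drawn as aldehyde tautomer) | C=CC[C@@]1(C)OC(CC=O)=CC1=O | intermediate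
6 | Eschenmoser's salt | C[N+](C)=C.[I-] | starting material
7 | (R)‑2‑(2‑allyl‑2‑methyl‑3‑oxo‑2,3‑dihydrofuran‑5‑yl)prop‑2‑enal | C=CC[C@@]1(C)OC(C(=C)C=O)=CC1=O | intermediate
8 | tulipalin A (3‑methylenedihydrofuran‑2(3H)‑one) | C=C1CCOC1=O | starting material
9 | 3‑[(methylsulfonyl)methyl]furan‑2(5H)‑one | CS(=O)(=O)CC1=CCOC1=O | intermediate
10 | tert‑butyldimethyl({3‑[(methylsulfonyl)methyl]furan‑2‑yl}oxy)silane | CC(C)(C)[Si](C)(C)Oc1occc1CS(C)(=O)=O | intermediate
11 | vinylogous aldol adduct (5R,6S,10R) | C=CC[C@@]1(C)OC(=CC1=O)C(=C)[C@@H](O)[C@H]1OC(=O)C(CS(C)(=O)=O)=C1 | intermediate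
12 | C‑5 TES ether of 11 | C=CC[C@@]1(C)OC(=CC1=O)C(=C)[C@@H](O[Si](CC)(CC)CC)[C@H]1OC(=O)C(CS(C)(=O)=O)=C1 | intermediate
13 | seco‑aldehyde | O=CC[C@@]1(C)OC(=CC1=O)C(=C)[C@@H](O[Si](CC)(CC)CC)[C@H]1OC(=O)C(CS(C)(=O)=O)=C1 | intermediate
14 | 8‑O‑desmethacryloyl‑5‑O‑TES‑isogoiazensolide | O[C@H]1C[C@@]2(C)OC(=CC2=O)C(=C)[C@@H](O[Si](CC)(CC)CC)[C@H]2OC(=O)C(=C)[C@@H]21 | intermediate
15 | methacryloyl chloride | C=C(C)C(Cl)=O | starting material
16 | 5‑O‑TES‑isogoiazensolide | C=C(C)C(=O)O[C@H]1C[C@@]2(C)OC(=CC2=O)C(=C)[C@@H](O[Si](CC)(CC)CC)[C@H]2OC(=O)C(=C)[C@@H]21 | intermediate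
17 | isogoiazensolide | C=C(C)C(=O)O[C@H]1C[C@@]2(C)OC(=CC2=O)C(=C)[C@@H](O)[C@H]2OC(=O)C(=C)[C@@H]21 | target

## Summary

**Total steps:** 11. **Longest linear sequence:** 9 (steps 1, 2, 3, 6, 7, 8, 9, 10, 11 from compound 1); the butenolide branch (steps 4, 5) joins at step 6.

**Three steps most likely to fail:**

1. **Step 9 (SmI2 radical macrocyclisation).** Risks: strain of the ten‑membered closure; competing 5‑exo attack of the C‑8 ketyl on furanone C‑3 (giving a 7‑oxanorbornanone, disfavoured by strain and by attack at a fully substituted donor‑bearing carbon); reductive C‑10–O cleavage of the furanone; over‑reduction of the product; wrong C‑8 epimer.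
   Fallback: close the ring at a different bond. Join the fragments first by intermolecular C‑7–C‑8 coupling of the C‑8 aldehyde with the butenolide, then form the carbocycle by intramolecular Nozaki–Hiyama–Kishi addition of a C‑4 vinyl iodide to a C‑5 aldehyde. If only C‑8 is wrong, the 8‑epimer is corrected in step 10 by Mitsunobu esterification with methacrylic acid (inversion).

2. **Step 6 (asymmetric vinylogous aldol).** Risks: acrolein 7 is polymerisation‑prone; 1,4‑ versus 1,2‑addition; the furanone carbonyl may bind the silicon Lewis acid; anti/syn and facial selectivity are unproven on this enal.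
   Fallback: stop relying on simple diastereoselection. Use a threo‑tolerant enantioselective aldol (e.g. Ti/BINOL) to fix C‑6 only, oxidise C‑5–OH to the enone (Dess–Martin), and set 5R by reagent‑controlled CBS reduction.

3. **Step 1 (Pd asymmetric allylation creating C‑10).** Risks: enantioselectivity with an unsubstituted allyl unit on this stabilised furanolate is unproven; C‑4 allylation is possible.
   Fallback: do not create C‑10 on the preformed furanone. Take the tertiary carbinol from the chiral pool (e.g. Sharpless‑derived 2‑methylglycidol elaborated to an α′‑hydroxy ynone) and form the 3(2H)‑furanone by Au(I)‑ or Et2NH‑mediated 5‑endo cyclisation.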